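You cannot take more links out of a flask than its limiting reagent pays in, so keep books on that reagent and let one number move the entries.

| setting | Monday's | Tuesday's | dusk | autumn |
|---|---|---|---|---|
| first end groups | 20 mM | 20 mM | 20 mM | 20 mM |
| second end groups | 0.67 equiv | 1.5 equiv | 1.00 equiv | 1.00 equiv |
| scavenger | 0.50 equiv | 0.50 equiv | 0.500 equiv | 0.500 equiv |
| remark | run made earlier | run made earlier |  |  |
| time |  |  | 4.0 min | 12 min |

| Monday's: time / min | Monday's: links / % | Tuesday's: time / min | Tuesday's: links / % |
|---|---|---|---|
| 0.500 | 33 | 1.00 | 70 |
| 1.33 | 47 | 2.00 | 69 |
| 2.50 | 48 | 3.00 | 68 |
| 4.00 | 46 | 4.00 | 60 |

(scatter of a reading: 2 percentage points)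

- which of the two there is more of at the end, dusk (links / over-reaction product)
- which of the two there is more of at the end, autumn (links / over-reaction product)
- links at the end, in percent of the first end groups charged, dusk
- links at the end, in percent of the first end groups charged, autumn



Dusk and autumn charge second end groups at 1.00 equiv, level with the first, so I keep the books on first end groups, which I take as the limiting reagent, in percent of the charge. This reckoning is my own.

1. Paying in. Monday's peak reading of 48% is 71.6% of what its second end groups allow, and Tuesday's first reading is 70%. So I enter 70.0% under links for both flasks, and the rest stays outside these accounts.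

2. Dating. The entry is dated 1.00 min, the time of that first Tuesday reading.

3. Paying out. Replace Tuesday's flat stretch by its mean, 69.0% at 2.00 min. The last reading is 60% at 4.00 min, which gives a first-order loss of 0.0699 min⁻¹. That rests on a fall of 9 percentage points against a scatter of 2 points, and I carry it unchanged to 1.00 equiv. The link half-life, the time in which links halve with nothing feeding them, is 9.92 min.

4. Closing. [links] = entry × exp(−loss × time since the entry), and whatever leaves is booked as over-reaction product. Dusk closes at 56.8% links and 13.2% over-reaction product. Autumn closes at 32.5% links and 37.5% over-reaction product, so in autumn over-reaction product leads. In these books the two accounts cross at 10.9 min.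

5. Error. The same curve gives 65.3% at Tuesday's 2.00 min against a reading of 69%, so I carry that gap of about 3.7 points on both answers.

The forecast gives links and 62% for dusk, links and 58% for autumn: “Links should still exceed over-reaction product at both times”. My books part from it on the link figures for both flasks and on which of the two leads in autumn.

The flask gives dusk links, with 55.4% links and 15.9% over-reaction product. Autumn gives over-reaction product, with 33.1% links and 40.8% over-reaction product.

    first end groups + second end groups ⇌ links + released group (K = 1.80, k = 2.00 M⁻¹ s⁻¹)
    first end groups + released group ⇌ idle adduct, settled at all times (K = 26.0 M⁻¹)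
    scavenger + released group → scavenged by-product (k = 6.20 M⁻¹ s⁻¹)
    2 first end groups → homo dimer (k = 0.0470 M⁻¹ s⁻¹)
    links → over-reaction product (k = 0.00120 s⁻¹)

The link half-life puts 46.4% of the two accounts under links at 12 min. Autumn holds 73.9% in them, so that share makes 34.3% links, and autumn shows 33.1%. Take the neighbour of autumn charged with 2.00 equiv of scavenger, at the same time. It leaves 1.9% of its first end groups free and holds 93.9% in the two accounts. The same share makes 43.5% links there, and that neighbour shows 43.2%.

(The numbers in the tables were generated by integration with constants of no real substance; noise was put on by code.)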